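## Structural features

The target is a biflavone: two 2-(4-hydroxyphenyl)chromen-4-ones joined by one aryl–aryl bond between C8 of unit 1 and C6'' of unit 2 (unit 1 is numbered 2 to 8a with ring B 1' to 6', unit 2 is numbered 2'' to 8a'' with ring B 1''' to 6'''). Unit 1 carries the only methyl ether, at O7, and a chelated hydroxyl at C5; unit 2 has hydroxyls at C5'' and C7'', and each ring B ends in a 4-hydroxyl. There is no stereogenic carbon; the biaryl bond has four ortho substituents (the O7 methyl ether and the ring oxygen at C8a on one side, the oxygens at C5'' and C7'' on the other), so rotation is hindered, but no axial descriptor is specified and the racemic axis is the goal. The fragile groups are the five phenols, which oxidise and alkylate easily, the two pyranone enones, which open with strong base and can be over-reduced, and the 5-hydroxyflavone motif, which can open and reclose under hot acid so that C6 and C8 substituents exchange. The real difficulty lies in three selectivity problems: forming the tetra-ortho-substituted C8–C6'' bond at exactly these positions, placing one methyl on O7 among six oxygens, and telling apart the oxygens at C5 and C8a of unit 1, which flank the same carbon C4a. The key step exploits that ring A of unit 1 (C4a, C5, C6, C7, C8, C8a) is an acylphloroglucinol monomethyl ether, that is, a Claisen-cyclised tetraketide. Such a ring can be stored as a 3-aryl-4-methoxy-2-pyranone in which the pyranone C3–aryl bond is already the C8–C6'' bond, the 4-methoxyl is already the 7-methoxyl, and the lactone carbonyl carbon is the future C8a.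

## Logic of the disconnections

18 to 17: the five O–CH2Ph bonds are cut. All phenols stay masked by one kind of group until the end and are released in a single neutral reductive step. The forward step must leave the methyl ether, both enones and the biaryl untouched.

17 to 15: the O1–C2 bond of unit 1 is cut and the C2=C3 unsaturation is taken back to the chalcone level. This traces the pyranone ring and ring B of unit 1 to a cinnamoyl chain on ring A. The forward oxidative closure needs the C8a oxygen to be the only free hydroxyl next to the ketone, so that the ring can close in one direction only.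

15 to 14: the O5–benzyl bond is cut. The two phenols that flank the ketone are told apart here by their surroundings, one beside a ring hydrogen and one beside the bulky biaryl. The forward alkylation must take the unhindered oxygen and stop after one equivalent.

14 to 12: the C4a–C8a bond of ring A of unit 1 is cut, turning the arene into an opened tetraketide and then into its lactone. The gain is large: a hexasubstituted benzene ring is replaced by a pyranone whose C3 substituent and 4-methoxyl fix the biaryl position and the methyl position beforehand. The forward step must fold in the Claisen mode only and must leave the enone intact under methoxide.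

12 to 8 and 11: the bond between the pyranone 6-methylene carbon and the ketone carbonyl is cut. It uses the vinylogous acidity of the 6-methyl group and joins two fragments of comparable size. The forward step needs 1,2-acylation of a soft dienolate by an unsaturated acyl donor, without conjugate addition and without double acylation.

11 to 9: the amide C–N bond is cut. The acyl donor is tuned for carbonyl attack and the simpler precursor is a catalogue acid. The forward step must preserve the E alkene.

8 to 5 and 7: the bond between pyranone C3 and flavone C6'', the future C8–C6'' bond, is cut. The hindered biaryl bond is made while one partner is a small monocyclic vinylogous α-bromo ester, not a second flavone, and the 4-methoxyl is already in place. The forward cross-coupling must outpace loss of boron from a very electron-rich, di-ortho-substituted arylboron reagent.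

7 to 6: the C3–Br bond is cut. The electrophile comes in one step from a catalogue pyranone. Bromination must occur at the ring carbon C3 and not at the 6-methyl group.

5 to 4: the C6''–B bond is cut. The nucleophile is traced to an aryl iodide. The borylation must tolerate two flanking benzyloxy groups.

4 to 3: the O5''–benzyl bond is cut. The last free phenol of unit 2 is capped only after it has done its directing work. The alkylation must overcome chelation and the neighbouring iodine.

3 to 2: the C6''–I bond is cut. The position of the future biaryl bond on unit 2 is set by the free chelated 5-hydroxyl, which steers the electrophile to its ortho carbon. The forward step needs C6 over C8 selectivity and mono-iodination.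

2 to 1: the O7''– and O4'''–benzyl bonds are cut, which leads back to a natural flavone with the whole of unit 2 in place. The forward alkylation relies on the inertness of the chelated 5-hydroxyl.

## Other disconnections considered

Alternative 1: The cut is the C8–C6'' bond itself, made last between two flavones derived from 1 and tied together through an O7–CH2–O5'' acetal. In the forward key step the tethered 8-iodide A2 would give the bridged biflavone A1 under Pd(OAc)2 catalysis with a bulky phosphine and a carbonate or pivalate base. Zerovalent palladium inserts into C8–I, C6''–H is cleaved by concerted metalation–deprotonation through an eight-membered palladacycle, and reductive elimination closes the seven-membered dioxepine.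

- In its favour: both halves come from 1 with their pyranone rings intact. The tether allows only C6''–H to be reached, so the biaryl regiochemistry is not in question. Iodination at C8 of a 5-O-alkyl flavone follows the natural preference.
- Against it here: the mixed acetal must join the most reactive hydroxyl of one flavone (O7) to the least reactive, chelated hydroxyl of the other (O5''). Unit 1 must carry benzyl groups at O5 and O4' but not at O7, the reverse of the natural order of reactivity. After A1 the bridge must be cleaved and O7 methylated in the presence of the freed 5''-hydroxyl, which is plausible because that hydroxyl is chelated but costs two more operations.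
- Comparison: on the mechanistic side the catalytic C–H arylation is at least the equal of the chosen recyclisation in predictability. The alternative is better in one respect: the methyl group is introduced late, so the same intermediate could also serve the parent biflavone and other methyl ethers. On structure the chosen plan is stronger, because the methoxyl and the biaryl position are both carried into the key step already fixed. In step count the alternative is expected to be equal or somewhat longer because of the protecting-group interchange and the tether.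

Alternative 2: The cut is both aryl ether bonds, O1–C8a and O1''–C8a''. In the forward key step the biaryl bis(1,3-diketone) A4, which bears a fluorine at each future C8a, would close both pyranone rings with K2CO3 in DMF by two intramolecular nucleophilic aromatic substitutions, giving A3.

- In its favour: two rings form in one operation, and the diketones are already at the flavone oxidation level, so no oxidation is needed. Each fluoride has an ortho carbonyl and only meta alkoxy groups, so the substitution is electronically sound. The fluorine marks which carbon becomes C8a, so the ambiguity between the C5 and C8a oxygens never arises. On this point the alternative is better than the chosen plan, which must settle it by a sterically controlled benzylation.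
- Against it here: A4 needs two pentasubstituted fluoroarenes built from simple benzenes, so 1 cannot be used. The tetra-ortho biaryl bond and two diketone syntheses remain to be done. A3 carries methyl ethers at both O5 and O7, so one must be removed selectively before hydrogenolysis.
- Comparison: mechanistically the alternative is the simpler and more robust key step. Structurally it postpones the hard problems (biaryl bond, methyl placement) without solving them. It is judged clearly longer in steps.

Alternative 3: The cut is C8''–C8a'' and C5''–C4a'', so that ring A of unit 2 is built last. In the forward key step the bis-silyl dienol ether A6, an acetoacetate diene carrying unit 1 on its carbon 2, would add across C5–C6 of the bromopyranone A7 (terminal diene carbon to C6, ketene acetal carbon to C5). Loss of HBr, methanol and the silyl groups would then give A5 with free 5''- and 7''-hydroxyls.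

- In its favour: two carbon–carbon bonds form in the step, one more than in the chosen key step. A5 is a single hydrogenolysis away from 18, so the endgame is shorter than that of the chosen plan. Ring A of unit 2 needs no protecting groups.
- Against it here: A6 requires α-arylation of an acetoacetate at a di-ortho-substituted position of unit 1 and double silylation next to a bulky aryl group that twists the diene. A7 is a monocyclic bromopyranone that has to be made. After conjugate addition a 4-pyranone can open by loss of its ring oxygen instead of closing the new ring, so retention of O1''–C8a'' is a real chemoselectivity question. Lewis acid activation would endanger the benzyl ethers.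
- Comparison: the alternative is the equal of the chosen plan in convergence and the better in post-key-step economy. The chosen recyclisation rests on a closer reaction class and on precursors that are reached by standard enolate and cross-coupling chemistry, and the total step count of the alternative is expected to be higher because both coupling partners need several steps.

Key step: step 9

## Remarks and assumptions

- Numbering: the 8-linked, methylated flavone is unit 1 and the 6-linked flavone is unit 2, so the target is 7-O-methylagathisflavone in this numbering.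
- The biaryl axis carries no descriptor, so the racemic atropisomer mixture is accepted.
- The enol ether double bond of the ring-opened intermediate 13 is E by the sequence rules (ester over aryl, methoxyl over methylene), although the ester and the ketone chain are cis; it is named and drawn accordingly.
- Assumption: 4-methoxy-6-methylpyran-2-one (6) and (E)-4-benzyloxycinnamic acid (9) are catalogue compounds.
- Changes made for safety:
  - A bromopyranone is used as the coupling electrophile, so the methoxyl is in place before the coupling.
  - An N-methoxy-N-methylamide is used as the acyl donor, to suppress conjugate addition.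

## Route

Step 1
Reactants: 1 apigenin
Product: 2 7,4'-di-O-benzylapigenin
Conditions: BnBr (2.1 equiv), K2CO3, DMF, 40 °C
Reagents that add atoms: benzyl bromide, BrCc1ccccc1
Why: Williamson ether synthesis; the 7- and 4'-hydroxyls are the acidic, unchelated phenols, whereas the 5-hydroxyl is hydrogen-bonded to the C4 carbonyl and should stay free with two equivalents of halide at moderate temperature.

Step 2
Reactants: 2 7,4'-di-O-benzylapigenin
Product: 3 6-iodo-7,4'-di-O-benzylapigenin
Conditions: BnMe3N·ICl2 (1.1 equiv), CaCO3, CH2Cl2–MeOH, rt
Reagents that add atoms: benzyltrimethylammonium dichloroiodate, C[N+](C)(C)Cc1ccccc1.Cl[I-]Cl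
Why: Electrophilic aromatic iodination; in 5-hydroxy-7-alkoxyflavones the free chelated phenol directs the electrophile to its ortho carbon C6 (5-O-alkyl flavones react at C8 instead), the buffered mild reagent limits di-iodination, and ring B is deactivated by the pyranone.

Step 3
Reactants: 3 6-iodo-7,4'-di-O-benzylapigenin
Product: 4 6-iodo-5,7,4'-tri-O-benzylapigenin
Conditions: BnBr (3 equiv), K2CO3, nBu4NI (cat.), DMF, 70 °C
Reagents that add atoms: benzyl bromide, BrCc1ccccc1
Why: Williamson etherification of the chelated, iodine-flanked phenol under more forcing conditions; capping O5 keeps a phenoxide out of the palladium steps and the later enolate chemistry.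

Step 4
Reactants: 4 6-iodo-5,7,4'-tri-O-benzylapigenin
Product: 5 5,7-bis(benzyloxy)-2-(4-benzyloxyphenyl)-6-(4,4,5,5-tetramethyl-1,3,2-dioxaborolan-2-yl)chromen-4-one
Conditions: B2pin2, PdCl2(dppf) (5 mol%), KOAc, 1,4-dioxane, 90 °C
Reagents that add atoms: bis(pinacolato)diboron, CC1(C)OB(OC1(C)C)B1OC(C)(C)C(C)(C)O1
Why: Miyaura borylation; the aryl iodide adds to zerovalent palladium, acetate-assisted transmetalation with the diboron and reductive elimination give the pinacol boronate, and the weak acetate base should not trigger homocoupling.

Step 5
Reactants: 6 4-methoxy-6-methylpyran-2-one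
Product: 7 3-bromo-4-methoxy-6-methylpyran-2-one
Conditions: NBS (1.05 equiv), MeCN, rt, dark
Reagents that add atoms: N-bromosuccinimide, O=C1CCC(=O)N1Br
Why: Electrophilic bromination of the enol ether carbon C3 (α to the lactone carbonyl, β to the methoxyl); ionic conditions in the dark avoid radical bromination of the 6-methyl group.

Step 6
Reactants: 5 5,7-bis(benzyloxy)-2-(4-benzyloxyphenyl)-6-(4,4,5,5-tetramethyl-1,3,2-dioxaborolan-2-yl)chromen-4-one; 7 3-bromo-4-methoxy-6-methylpyran-2-one
Product: 8 3-[5,7-bis(benzyloxy)-2-(4-benzyloxyphenyl)-4-oxochromen-6-yl]-4-methoxy-6-methylpyran-2-one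
Conditions: Pd2(dba)3 (2.5 mol%), SPhos (10 mol%), K3PO4, toluene–H2O 10:1, 90 °C
Reagents that add atoms: none
Why: Suzuki–Miyaura coupling; the vinylogous α-bromo ester adds readily to zerovalent palladium, and the bulky electron-rich biarylphosphine is chosen because it speeds transmetalation and reductive elimination with di-ortho-alkoxy arylboron partners, so that coupling should outrun loss of boron.

Step 7
Reactants: 9 (E)-4-benzyloxycinnamic acid
Product: 11 (E)-N-methoxy-N-methyl-3-[4-(benzyloxy)phenyl]prop-2-enamide, via acyl imidazolide 10 (not isolated)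
Conditions: CDI, CH2Cl2, rt; then MeNH(OMe)·HCl, rt
Reagents that add atoms: N,O-dimethylhydroxylamine hydrochloride, CNOC.Cl
Why: Amide formation through the acyl imidazolide; it gives a non-enolisable Weinreb amide, and the E alkene is not touched.

Step 8
Reactants: 8 3-[5,7-bis(benzyloxy)-2-(4-benzyloxyphenyl)-4-oxochromen-6-yl]-4-methoxy-6-methylpyran-2-one; 11 (E)-N-methoxy-N-methyl-3-[4-(benzyloxy)phenyl]prop-2-enamide
Product: 12 3-[5,7-bis(benzyloxy)-2-(4-benzyloxyphenyl)-4-oxochromen-6-yl]-6-[(E)-4-(4-benzyloxyphenyl)-2-oxobut-3-enyl]-4-methoxypyran-2-one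
Conditions: LiN(SiMe3)2 (2.2 equiv), THF, −78 °C; then 11 (1.3 equiv), −78 to −20 °C; aq. NH4Cl
Reagents that add atoms: none
Why: Claisen-type C-acylation of a pyranone dienolate with a Weinreb amide; the 6-methyl group is the only acidic site because C3 is arylated, the amide is a poor conjugate acceptor so 1,2-attack is expected, and the chelated tetrahedral adduct (or, if it collapses early, the second equivalent of base) prevents double acylation.

Step 9
Reactants: 12 3-[5,7-bis(benzyloxy)-2-(4-benzyloxyphenyl)-4-oxochromen-6-yl]-6-[(E)-4-(4-benzyloxyphenyl)-2-oxobut-3-enyl]-4-methoxypyran-2-one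
Product: 14 (E)-2',6'-dihydroxy-4'-methoxy-3'-[5,7-bis(benzyloxy)-2-(4-benzyloxyphenyl)-4-oxochromen-6-yl]-4-benzyloxychalcone, via ring-opened methyl ester 13 (not isolated)
Conditions: Mg(OMe)2 (6 equiv), MeOH–THF, 65 °C; then cold aq. HCl to pH 4
Reagents that add atoms: none
Why: Magnesium-bound methoxide adds to the hindered lactone carbonyl and opens the 2-pyranone to the enol ether ester 13, whose ring-derived double bond (E by the sequence rules) keeps the ester and the ketone chain cis. The 5,7-diketone of 13 is held as a magnesium chelate, and its central carbon (future C4a) attacks the ester carbon (future C8a) and expels methoxide. Ring A of unit 1 closes in a 6-exo-trig Claisen (Dieckmann-type) mode, and the cyclic triketone enolises irreversibly to the arene, which drives the sequence. The closest known reaction type is the Mg(OMe)2-mediated recyclisation of 6-(2-oxoalkyl)-4-methoxy-2-pyranones to acylphloroglucinol monomethyl ethers. No stereocentre is formed; the E enone is the thermodynamic isomer, so reversible methoxide addition to it should do no lasting harm. The step needs Claisen over aldol folding, which the substrate secures because the carbon that becomes C8 is a fully substituted sp2 carbon without a proton, and it needs C- over O-cyclisation of the diketone (which would lead to a 4-pyranone), which the magnesium chelate favours. The pyranone 4-methoxyl arrives as the 7-methoxyl and the C3–aryl bond as the C8–C6'' bond, so neither position is open to question in this step. Cold, mildly acidic work-up and direct use of the crude product should limit closure of 14 to flavanones.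

Step 10
Reactants: 14 (E)-2',6'-dihydroxy-4'-methoxy-3'-[5,7-bis(benzyloxy)-2-(4-benzyloxyphenyl)-4-oxochromen-6-yl]-4-benzyloxychalcone
Product: 15 (E)-6'-benzyloxy-2'-hydroxy-4'-methoxy-3'-[5,7-bis(benzyloxy)-2-(4-benzyloxyphenyl)-4-oxochromen-6-yl]-4-benzyloxychalcone
Conditions: BnBr (1.05 equiv), K2CO3 (1.2 equiv), DMF, 0 °C to rt
Reagents that add atoms: benzyl bromide, BrCc1ccccc1
Why: Regioselective Williamson mono-benzylation; the phenoxide beside the ring hydrogen (future O5) is accessible, whereas the one beside the di-ortho-substituted biaryl (future O1) is shielded and stays chelated, and any material that has closed through the hindered oxygen and is then benzylated is flavanone 16, which step 11 also carries forward.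

Step 11
Reactants: 15 (E)-6'-benzyloxy-2'-hydroxy-4'-methoxy-3'-[5,7-bis(benzyloxy)-2-(4-benzyloxyphenyl)-4-oxochromen-6-yl]-4-benzyloxychalcone
Product: 17 5,4',5'',7'',4'''-penta-O-benzyl-7-O-methylagathisflavone, via flavanone 16 (not isolated)
Conditions: I2 (10 mol%), DMSO, 120 °C
Reagents that add atoms: none
Why: Iodine-catalysed oxidative cyclisation of a 2'-hydroxychalcone; intramolecular oxa-Michael addition of the only free hydroxyl gives flavanone 16, α-iodination and loss of HI give the flavone, and DMSO reoxidises HI to I2. Because only the oxygen next to the biaryl is free, O1–C2 must form from the C8a oxygen, which gives the 8-linked unit 1.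

Step 12
Reactants: 17 5,4',5'',7'',4'''-penta-O-benzyl-7-O-methylagathisflavone
Product: 18 7-O-methylagathisflavone (unit numbering as above)
Conditions: H2 (1 atm), 10% Pd/C, THF–MeOH, rt
Reagents that add atoms: none
Why: Catalytic hydrogenolysis of the five benzyl ethers; the aryl methyl ether is inert, and at ambient pressure and temperature the flavone enones should not be reduced.

## Compound list

1 | apigenin, 5,7-dihydroxy-2-(4-hydroxyphenyl)chromen-4-one | O=c1cc(-c2ccc(O)cc2)oc2cc(O)cc(O)c12 | starting material
2 | 7,4'-di-O-benzylapigenin, 7-benzyloxy-2-(4-benzyloxyphenyl)-5-hydroxychromen-4-one | O=c1cc(-c2ccc(OCc3ccccc3)cc2)oc2cc(OCc3ccccc3)cc(O)c12 | intermediate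
3 | 6-iodo-7,4'-di-O-benzylapigenin, 7-benzyloxy-2-(4-benzyloxyphenyl)-5-hydroxy-6-iodochromen-4-one | O=c1cc(-c2ccc(OCc3ccccc3)cc2)oc2cc(OCc3ccccc3)c(I)c(O)c12 | intermediate
4 | 6-iodo-5,7,4'-tri-O-benzylapigenin, 5,7-bis(benzyloxy)-2-(4-benzyloxyphenyl)-6-iodochromen-4-one | O=c1cc(-c2ccc(OCc3ccccc3)cc2)oc2cc(OCc3ccccc3)c(I)c(OCc3ccccc3)c12 | intermediate
5 | 5,7-bis(benzyloxy)-2-(4-benzyloxyphenyl)-6-(4,4,5,5-tetramethyl-1,3,2-dioxaborolan-2-yl)chromen-4-one | CC1(C)OB(c2c(OCc3ccccc3)cc3oc(-c4ccc(OCc5ccccc5)cc4)cc(=O)c3c2OCc2ccccc2)OC1(C)C | intermediate
6 | 4-methoxy-6-methylpyran-2-one | COc1cc(C)oc(=O)c1 | starting material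
7 | 3-bromo-4-methoxy-6-methylpyran-2-one | COc1cc(C)oc(=O)c1Br | intermediate
8 | 3-[5,7-bis(benzyloxy)-2-(4-benzyloxyphenyl)-4-oxochromen-6-yl]-4-methoxy-6-methylpyran-2-one | COc1cc(C)oc(=O)c1-c1c(OCc2ccccc2)cc2oc(-c3ccc(OCc4ccccc4)cc3)cc(=O)c2c1OCc1ccccc1 | intermediate
9 | (E)-4-benzyloxycinnamic acid, (E)-3-[4-(benzyloxy)phenyl]prop-2-enoic acid | O=C(O)/C=C/c1ccc(OCc2ccccc2)cc1 | starting material
10 | (E)-1-(imidazol-1-yl)-3-[4-(benzyloxy)phenyl]prop-2-en-1-one (acyl imidazolide) | O=C(/C=C/c1ccc(OCc2ccccc2)cc1)n1ccnc1 | intermediate
11 | (E)-N-methoxy-N-methyl-3-[4-(benzyloxy)phenyl]prop-2-enamide | CON(C)C(=O)/C=C/c1ccc(OCc2ccccc2)cc1 | intermediate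
12 | 3-[5,7-bis(benzyloxy)-2-(4-benzyloxyphenyl)-4-oxochromen-6-yl]-6-[(E)-4-(4-benzyloxyphenyl)-2-oxobut-3-enyl]-4-methoxypyran-2-one | COc1cc(CC(=O)/C=C/c2ccc(OCc3ccccc3)cc2)oc(=O)c1-c1c(OCc2ccccc2)cc2oc(-c3ccc(OCc4ccccc4)cc3)cc(=O)c2c1OCc1ccccc1 | intermediate
13 | methyl (2E,8E)-2-[5,7-bis(benzyloxy)-2-(4-benzyloxyphenyl)-4-oxochromen-6-yl]-9-[4-(benzyloxy)phenyl]-3-methoxy-5,7-dioxonona-2,8-dienoate | COC(=O)/C(c1c(OCc2ccccc2)cc2oc(-c3ccc(OCc4ccccc4)cc3)cc(=O)c2c1OCc1ccccc1)=C(/OC)CC(=O)CC(=O)/C=C/c1ccc(OCc2ccccc2)cc1 | intermediate
14 | (E)-2',6'-dihydroxy-4'-methoxy-3'-[5,7-bis(benzyloxy)-2-(4-benzyloxyphenyl)-4-oxochromen-6-yl]-4-benzyloxychalcone | COc1cc(O)c(C(=O)/C=C/c2ccc(OCc3ccccc3)cc2)c(O)c1-c1c(OCc2ccccc2)cc2oc(-c3ccc(OCc4ccccc4)cc3)cc(=O)c2c1OCc1ccccc1 | intermediate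
15 | (E)-6'-benzyloxy-2'-hydroxy-4'-methoxy-3'-[5,7-bis(benzyloxy)-2-(4-benzyloxyphenyl)-4-oxochromen-6-yl]-4-benzyloxychalcone | COc1cc(OCc2ccccc2)c(C(=O)/C=C/c2ccc(OCc3ccccc3)cc2)c(O)c1-c1c(OCc2ccccc2)cc2oc(-c3ccc(OCc4ccccc4)cc3)cc(=O)c2c1OCc1ccccc1 | intermediate
16 | 5-benzyloxy-8-[5,7-bis(benzyloxy)-2-(4-benzyloxyphenyl)-4-oxochromen-6-yl]-2-(4-benzyloxyphenyl)-7-methoxychroman-4-one (racemic at C2) | COc1cc(OCc2ccccc2)c2C(=O)CC(c3ccc(OCc4ccccc4)cc3)Oc2c1-c1c(OCc2ccccc2)cc2oc(-c3ccc(OCc4ccccc4)cc3)cc(=O)c2c1OCc1ccccc1 | intermediate
17 | 5,4',5'',7'',4'''-penta-O-benzyl-7-O-methylagathisflavone | COc1cc(OCc2ccccc2)c2c(=O)cc(-c3ccc(OCc4ccccc4)cc3)oc2c1-c1c(OCc2ccccc2)cc2oc(-c3ccc(OCc4ccccc4)cc3)cc(=O)c2c1OCc1ccccc1 | intermediate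
18 | 7-O-methylagathisflavone, 8-[5,7-dihydroxy-2-(4-hydroxyphenyl)-4-oxochromen-6-yl]-5-hydroxy-2-(4-hydroxyphenyl)-7-methoxychromen-4-one | COc1cc(O)c2c(=O)cc(-c3ccc(O)cc3)oc2c1-c1c(O)cc2oc(-c3ccc(O)cc3)cc(=O)c2c1O | target

## Step count and risk assessment

Total step count: 12. Longest linear sequence: 10 steps (steps 1, 2, 3, 4, 6, 8, 9, 10, 11, 12 from 1).

Least certain steps:

Step 9 (key step). The most likely failure is diversion of the opened tetraketide before the Claisen closure: reversible methoxide addition or premature oxa-Michael closure at the styryl ketone, or O-cyclisation of the diketone onto the enol ether carbon, competing with a closure that is slowed by the bulky flavonyl group beside the ester. The fallback takes the enone out of the recyclisation and builds the chalcone afterwards. It sets out from 8, whose 6-methyl anion (LiN(SiMe3)2, THF, −78 °C) would be acylated with N-methoxy-N-methylacetamide to give 3-[5,7-bis(benzyloxy)-2-(4-benzyloxyphenyl)-4-oxochromen-6-yl]-4-methoxy-6-(2-oxopropyl)pyran-2-one F1. Mg(OMe)2 in methanol, applied to this saturated ketone (the closest match to the known reaction class), should give the 2,6-dihydroxy-4-methoxy-3-(flavon-6-yl)acetophenone F2. Benzylation of the less hindered hydroxyl (BnBr, K2CO3) would give the 6-benzyloxy-2-hydroxy acetophenone F3. A Claisen–Schmidt condensation of F3 with 4-benzyloxybenzaldehyde (KOH, EtOH) comes back to the route at 15.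

Step 6. The most likely failure is loss of boron by protonolysis, because the boron-bearing carbon has oxygen donors at both ortho positions and at the para position, while transmetalation to a hindered palladium centre is slow. The fallback uses a hypervalent iodine electrophile that couples at room temperature. It sets out from 5. Triacetic acid lactone and PhI(OAc)2 (Na2CO3, water) would give the zwitterionic 6-methyl-2-oxo-3-(phenyliodonio)pyran-4-olate F4. Its coupling with 5 under Pd(OAc)2, P(t-Bu)3 and LiOH in DME–water at room temperature should give the 3-(flavon-6-yl)-4-hydroxy-6-methylpyran-2-one F5. O-Methylation (Me2SO4, K2CO3, acetone, which favours the 4-methoxy-2-pyranone) comes back to the route at 8.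

Step 8. The most likely failure is conjugate addition of the soft dienolate to the cinnamoyl unit, or stalling through proton transfer after early collapse of the tetrahedral adduct. The fallback replaces acylation by aldol addition and oxidation. It sets out from 11 and 8. Reduction of 11 with i-Bu2AlH (THF, −78 °C) would give (E)-4-benzyloxycinnamaldehyde F6. The lithium dienolate of 8 should add 1,2 to F6 at −78 °C to give the allylic alcohol, the 6-[(E)-4-(4-benzyloxyphenyl)-2-hydroxybut-3-enyl]pyranone F7 (a mixture of stereoisomers). Oxidation of F7 with Dess–Martin periodinane comes back to the route at 12.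

Step 10. The most likely failure is insufficient discrimination between the two chelatable hydroxyls, with alkylation at the hindered oxygen or double alkylation. The fallback uses a much bulkier electrophile and comes back only at the target. It sets out from 14. t-BuPh2SiCl and imidazole in DMF should silylate the unhindered hydroxyl to give the 6'-O-tert-butyldiphenylsilyl chalcone F8. I2 in DMSO would close it to the 5-O-silyl biflavone F9. n-Bu4NF would give the 5-hydroxy tetra-O-benzyl biflavone F10, and hydrogenolysis of F10 (H2, Pd/C) comes back to the route at 18.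

Step 11. The most likely failure is ring iodination of the electron-rich positions (C6 of unit 1, C8'' of unit 2) or acid-induced loss of benzyl groups with opening and reclosing of the hydroxyflavone at 120 °C. The fallback separates cyclisation from oxidation and avoids iodine. It sets out from 15, which would be closed with NaOAc in refluxing ethanol to 16, isolated this time. Dehydrogenation of 16 with DDQ in hot dioxane comes back to the route at 17. This fallback makes no compound outside the compound list (entry F0).

## Further compounds

F1 | step 9 | 3-[5,7-bis(benzyloxy)-2-(4-benzyloxyphenyl)-4-oxochromen-6-yl]-4-methoxy-6-(2-oxopropyl)pyran-2-one | COc1cc(CC(C)=O)oc(=O)c1-c1c(OCc2ccccc2)cc2oc(-c3ccc(OCc4ccccc4)cc3)cc(=O)c2c1OCc1ccccc1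
F2 | step 9 | 6-(3-acetyl-2,4-dihydroxy-6-methoxyphenyl)-5,7-bis(benzyloxy)-2-(4-benzyloxyphenyl)chromen-4-one | COc1cc(O)c(C(C)=O)c(O)c1-c1c(OCc2ccccc2)cc2oc(-c3ccc(OCc4ccccc4)cc3)cc(=O)c2c1OCc1ccccc1
F3 | step 9 | 6-(3-acetyl-4-benzyloxy-2-hydroxy-6-methoxyphenyl)-5,7-bis(benzyloxy)-2-(4-benzyloxyphenyl)chromen-4-one | COc1cc(OCc2ccccc2)c(C(C)=O)c(O)c1-c1c(OCc2ccccc2)cc2oc(-c3ccc(OCc4ccccc4)cc3)cc(=O)c2c1OCc1ccccc1
F4 | step 6 | 6-methyl-2-oxo-3-(phenyliodonio)pyran-4-olate | Cc1cc([O-])c([I+]c2ccccc2)c(=O)o1
F5 | step 6 | 3-[5,7-bis(benzyloxy)-2-(4-benzyloxyphenyl)-4-oxochromen-6-yl]-4-hydroxy-6-methylpyran-2-one | Cc1cc(O)c(-c2c(OCc3ccccc3)cc3oc(-c4ccc(OCc5ccccc5)cc4)cc(=O)c3c2OCc2ccccc2)c(=O)o1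
F6 | step 8 | (E)-3-[4-(benzyloxy)phenyl]prop-2-enal | O=C/C=C/c1ccc(OCc2ccccc2)cc1
F7 | step 8 | 3-[5,7-bis(benzyloxy)-2-(4-benzyloxyphenyl)-4-oxochromen-6-yl]-6-[(E)-4-(4-benzyloxyphenyl)-2-hydroxybut-3-enyl]-4-methoxypyran-2-one (racemic carbinol) | COc1cc(CC(O)/C=C/c2ccc(OCc3ccccc3)cc2)oc(=O)c1-c1c(OCc2ccccc2)cc2oc(-c3ccc(OCc4ccccc4)cc3)cc(=O)c2c1OCc1ccccc1
F8 | step 10 | (E)-6'-(tert-butyldiphenylsilyloxy)-2'-hydroxy-4'-methoxy-3'-[5,7-bis(benzyloxy)-2-(4-benzyloxyphenyl)-4-oxochromen-6-yl]-4-benzyloxychalcone | COc1cc(O[Si](c2ccccc2)(c2ccccc2)C(C)(C)C)c(C(=O)/C=C/c2ccc(OCc3ccccc3)cc2)c(O)c1-c1c(OCc2ccccc2)cc2oc(-c3ccc(OCc4ccccc4)cc3)cc(=O)c2c1OCc1ccccc1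
F9 | step 10 | 4',5'',7'',4'''-tetra-O-benzyl-5-O-(tert-butyldiphenylsilyl)-7-O-methylagathisflavone | COc1cc(O[Si](c2ccccc2)(c2ccccc2)C(C)(C)C)c2c(=O)cc(-c3ccc(OCc4ccccc4)cc3)oc2c1-c1c(OCc2ccccc2)cc2oc(-c3ccc(OCc4ccccc4)cc3)cc(=O)c2c1OCc1ccccc1
F10 | step 10 | 4',5'',7'',4'''-tetra-O-benzyl-7-O-methylagathisflavone | COc1cc(O)c2c(=O)cc(-c3ccc(OCc4ccccc4)cc3)oc2c1-c1c(OCc2ccccc2)cc2oc(-c3ccc(OCc4ccccc4)cc3)cc(=O)c2c1OCc1ccccc1
F0 | step 11 | none | none
A1 | alternative 1 | O7,O5''-methylene-bridged 5,4',7'',4'''-tetra-O-benzylagathisflavone | O=c1cc(-c2ccc(OCc3ccccc3)cc2)oc2c1c(OCc1ccccc1)cc1OCOc3c(-c12)c(OCc1ccccc1)cc1oc(-c2ccc(OCc4ccccc4)cc2)cc(=O)c31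
A2 | alternative 1 | 5-benzyloxy-2-(4-benzyloxyphenyl)-8-iodo-7-{[7-benzyloxy-2-(4-benzyloxyphenyl)-4-oxochromen-5-yl]oxymethoxy}chromen-4-one | O=c1cc(-c2ccc(OCc3ccccc3)cc2)oc2c(I)c(OCOc3cc(OCc4ccccc4)cc4oc(-c5ccc(OCc6ccccc6)cc5)cc(=O)c34)cc(OCc3ccccc3)c12
A3 | alternative 2 | 5'',7'',4',4'''-tetra-O-benzyl-5,7-di-O-methylagathisflavone | COc1cc(OC)c2c(=O)cc(-c3ccc(OCc4ccccc4)cc3)oc2c1-c1c(OCc2ccccc2)cc2oc(-c3ccc(OCc4ccccc4)cc3)cc(=O)c2c1OCc1ccccc1
A4 | alternative 2 | 1-[3-[2,6-bis(benzyloxy)-4-fluoro-3-[3-(4-benzyloxyphenyl)-3-oxopropanoyl]phenyl]-2-fluoro-4,6-dimethoxyphenyl]-3-(4-benzyloxyphenyl)propane-1,3-dione | COc1cc(OC)c(C(=O)CC(=O)c2ccc(OCc3ccccc3)cc2)c(F)c1-c1c(OCc2ccccc2)cc(F)c(C(=O)CC(=O)c2ccc(OCc3ccccc3)cc2)c1OCc1ccccc1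
A5 | alternative 3 | 5,4',4'''-tri-O-benzyl-7-O-methylagathisflavone | COc1cc(OCc2ccccc2)c2c(=O)cc(-c3ccc(OCc4ccccc4)cc3)oc2c1-c1c(O)cc2oc(-c3ccc(OCc4ccccc4)cc3)cc(=O)c2c1O
A6 | alternative 3 | 5-benzyloxy-2-(4-benzyloxyphenyl)-7-methoxy-8-[1-methoxy-1,3-bis(trimethylsilyloxy)buta-1,3-dien-2-yl]chromen-4-one (ketene acetal geometry unspecified) | C=C(O[Si](C)(C)C)C(=C(OC)O[Si](C)(C)C)c1c(OC)cc(OCc2ccccc2)c2c(=O)cc(-c3ccc(OCc4ccccc4)cc3)oc12
A7 | alternative 3 | 5-bromo-2-(4-benzyloxyphenyl)pyran-4-one | O=c1cc(-c2ccc(OCc3ccccc3)cc2)occ1Br
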